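Two questions were put to the meeting about this flask, whose Z charge lies between those of two earlier runs.

| flask | Q | L | Z | remark | time |
|---|---|---|---|---|---|
| south-east | 0.028 M | 1.1 equiv | 0.34 equiv | run made earlier |  |
| north | 0.028 M | 1.1 equiv | 0.75 equiv | run made earlier |  |
| flask | 0.028 M | 1.10 equiv | 0.500 equiv |  | 2.5 h |

- south-east (time / min: Q / %, J / %): 6.00: 87, 14; 20.0: 72, 25; 30.0: 62, 35; 50.0: 52, 49; 80.0: 43, 54; 90.0: 39, 57; 120: 32, 61
- north (time / min: Q / %, J / %): 15.0: 77, 24; 30.0: 63, 37; 50.0: 52, 51; 60.0: 47, 50; 80.0: 40, 55; 90.0: 38, 57; 120: 29, 59

(standard deviation of a reading: 2 percentage points)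

- the numbers in the tables scatter with a standard deviation of 2 percentage points
- the earlier runs do not show how much of L is bound; that part of a forecast is a guess

- part of the Q that has reacted at 2.5 h
- share of the unused L that is free and not bound as E, at 2.5 h

Minutes. The first speaker reported that, in the last readings of the two runs, Q stands at 30.5 % of its charge on average. Q + J falls short of the charge by 9.50 %, a reading with about 2 percentage points of scatter, and she took this gap as bis adduct, J having met a second L.

The second speaker proposed dividing the rate at which J turns into bis adduct by the rate at which Q is used. If each step takes one L, L and time drop out, leaving a ratio s times J over Q. With J taken as roughly the Q used, this sums to: bis adduct = s × (ln of one over Q, less the fraction of Q used). The gap then reads s = 0.193, the selectivity factor.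

The third speaker applied this to the forecast, which gave c 74 % (70 % to 78 %) and fr 80 % (40 % to 98 %), held that “Z has no visible effect on the rate”, and called fr a guess. At that c, she reckoned, the flask holds 11.7 % bis adduct, leaving unused L at 24.3 % of the Q charged.

The flask gives c 71.7 % and fr 60.7 %, which is 19 points below the forecast.

    L + J → X + D (k = 0.00230 /M/s)
    Z + D → G (k = 0.0620 /M/s)
    Q + L → J + D (k = 0.0130 /M/s)
    L + D ⇌ E, settled at all times (K = 100 /M)

At that c, the factor reckons this flask's bis adduct X at 10.5 % of the Q charged, and the flask holds 8.91 %. Its unused L stands as free L, 17.8 % of the Q charged, and E, 11.5 %. In a neighbouring flask, L is cut to 0.440 equiv, the other charges and the time held, and c falls to 37.3 %. The same factor reckons X in that neighbouring flask at 1.81 %, and that flask holds 1.62 %.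

The earlier runs and the new flask come from a simulation with made-up constants, and the scatter is random.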